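**Plan**

1. Retrosynthesis: the acetates and the C13 PMB ether lead back to tetraol 30. Its C11 methylene and C12–OH come from a 20,11-γ-lactone with a C12 mesylate (the lactone oxygen is moved from C11 to C12). The 6β-OH/8α-OH pair comes from a Δ7-6-ketone, hence from a C6 silyl enol ether. Ring B is then cut at C8–C9 and C5–C10 (intramolecular [4+2], which also opens ring A), and C1–C10 by an sp3–sp2 coupling.
2. Feature used: in ring B the C6 oxygen lies between C5 and C7, so C5=C6(OSi)–C7=C8 is a 2-silyloxydiene. C20 (on C10) and C11 (on C9) are cis on ring B, so they can be tied as a butenolide C20(=O)–O–C11 that activates C9=C10, locks its geometry and puts a stereocentre (C11) next to it.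
3. Forward: fragment 1 (iodobutenolide 12, eight steps from isoprene monoepoxide) and fragment 2 (silyl dienol ether 20, four steps from mesityl oxide) are joined at C1–C10. One cycloaddition closes rings A and B together. Ring B is then oxygenated at C8, the lactone is reduced with oxygen transfer to C12, and the tetraol is acetylated and unmasked.
4. Stereochemistry: C13 from a Pd-catalysed asymmetric etherification; C11 and C12 from a reagent-controlled epoxidation; C5, C9, C10 from the cycloaddition (diene anti to the C11 side chain, lactone endo); C8 from α-face epoxidation of the enone; C6 from α-face hydride attack; final C12 by SN2 inversion.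

Key step: step 14

Remark on the chemistry: the (1R,2R) antipode of the diphosphine ligand in step 1 is assumed to give (S)-3; if the ether forms with the opposite sense, the (1S,2S) ligand is used and nothing else changes. Atom numbers C1–C20 are labdane numbers of the target.

Step 1
Reactants: 1 2-methyl-2-vinyloxirane (racemic); 2 4-methoxybenzyl alcohol
Product: 3 (S)-2-[(4-methoxybenzyl)oxy]-2-methylbut-3-en-1-ol
Conditions: Pd2(dba)3·CHCl3 (1 mol%), (1R,2R)-N,N'-bis[2-(diphenylphosphino)benzoyl]cyclohexane-1,2-diamine (3 mol%), BEt3 (1 mol%), CH2Cl2, rt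
Reagents that add atoms: none
Why: Pd-catalysed dynamic kinetic asymmetric allylic etherification, in which the two π-allyl complexes interconvert, the borate-bound alcohol is delivered to the tertiary terminus and the chiral ligand sets C13.

Step 2
Reactants: 3 (S)-2-[(4-methoxybenzyl)oxy]-2-methylbut-3-en-1-ol
Product: 4 (S)-2-[(4-methoxybenzyl)oxy]-2-methylbut-3-enal
Conditions: PhI(OAc)2, 2,2,6,6-tetramethylpiperidin-1-oxyl (10 mol%), CH2Cl2, rt
Reagents that add atoms: none
Why: Oxoammonium oxidation of the primary alcohol stops at the aldehyde, which has no α-hydrogen and so cannot epimerise at C13.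

Step 3
Reactants: 4 (S)-2-[(4-methoxybenzyl)oxy]-2-methylbut-3-enal; 5 (triphenylphosphoranylidene)acetaldehyde
Product: 6 (S,E)-4-[(4-methoxybenzyl)oxy]-4-methylhexa-2,5-dienal
Conditions: toluene, 90 °C
Reagents that add atoms: none
Why: Wittig olefination with the stabilised formyl ylide should give the (E)-enal (C11=C12); the α-alkoxy aldehyde is electrophilic enough despite its quaternary neighbour.

Step 4
Reactants: 6 (S,E)-4-[(4-methoxybenzyl)oxy]-4-methylhexa-2,5-dienal; 7 methyl [bis(2,2,2-trifluoroethoxy)phosphoryl]acetate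
Product: 8 methyl (2Z,4E,6S)-6-[(4-methoxybenzyl)oxy]-6-methylocta-2,4,7-trienoate
Conditions: KN(SiMe3)2, 18-crown-6, THF, −78 °C
Reagents that add atoms: none
Why: Still–Gennari olefination gives the (Z)-enoate, which places the C20 ester cis to C11 on the new C9=C10 bond as the later lactone requires.

Step 5
Reactants: 8 methyl (2Z,4E,6S)-6-[(4-methoxybenzyl)oxy]-6-methylocta-2,4,7-trienoate
Product: 9 methyl (Z)-3-[(2R,3S)-3-{(S)-2-[(4-methoxybenzyl)oxy]but-3-en-2-yl}oxiran-2-yl]prop-2-enoate
Conditions: 1,2:4,5-di-O-isopropylidene-β-D-erythro-2,3-hexodiulo-2,6-pyranose (30 mol%), KHSO5, K2CO3, nBu4NHSO4, MeCN/CH2(OMe)2–aq. Na2B4O7 buffer (pH 10.5), 0 °C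
Reagents that add atoms: potassium peroxymonosulfate, [K+].[O-]S(=O)(=O)OO
Why: Shi epoxidation, in which the chiral dioxirane attacks the most electron-rich, trans-disubstituted C11=C12 bond (the acrylate and the hindered vinyl group are left) with the facial sense it shows for trans-disubstituted alkenes, setting C11 (R) and C12 (S).

Step 6
Reactants: 9 methyl (Z)-3-[(2R,3S)-3-{(S)-2-[(4-methoxybenzyl)oxy]but-3-en-2-yl}oxiran-2-yl]prop-2-enoate
Product: 10 (S)-5-{(1S,2S)-1-hydroxy-2-[(4-methoxybenzyl)oxy]-2-methylbut-3-en-1-yl}furan-2(5H)-one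
Conditions: camphorsulfonic acid (10 mol%), H2O (2 equiv), CH2Cl2, 0 °C → rt
Reagents that add atoms: water, O
Why: Acid-promoted 5-exo opening of the allylic epoxide carbon C11 by the cis ester carbonyl (inversion at C11, retention at C12), then hydrolysis of the alkoxy-oxocarbenium ion, gives the butenolide; this is the known lactonisation of cis-4,5-epoxy-2-enoates.

Step 7
Reactants: 10 (S)-5-{(1S,2S)-1-hydroxy-2-[(4-methoxybenzyl)oxy]-2-methylbut-3-en-1-yl}furan-2(5H)-one
Product: 11 (S)-5-{(1S,2S)-1-[(tert-butyldimethylsilyl)oxy]-2-[(4-methoxybenzyl)oxy]-2-methylbut-3-en-1-yl}furan-2(5H)-one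
Conditions: tBuMe2SiOTf, 2,6-lutidine, CH2Cl2, −78 → 0 °C
Reagents that add atoms: tert-butyldimethylsilyl trifluoromethanesulfonate, CC(C)(C)[Si](C)(C)OS(=O)(=O)C(F)(F)F
Why: Silylation of the hindered secondary alcohol with a silyl triflate and a weak, non-nucleophilic base that does not deprotonate the butenolide γ-position (C11).

Step 8
Reactants: 11 (S)-5-{(1S,2S)-1-[(tert-butyldimethylsilyl)oxy]-2-[(4-methoxybenzyl)oxy]-2-methylbut-3-en-1-yl}furan-2(5H)-one
Product: 12 (S)-5-{(1S,2S)-1-[(tert-butyldimethylsilyl)oxy]-2-[(4-methoxybenzyl)oxy]-2-methylbut-3-en-1-yl}-3-iodofuran-2(5H)-one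
Conditions: I2, pyridine, CH2Cl2, rt
Reagents that add atoms: iodine, [I][I]
Why: α-Iodination of the unsaturated lactone by conjugate addition of pyridine, iodination of the enolate and elimination installs the halide at C10 for the coupling.

Step 9
Reactants: 13 4-methylpent-3-en-2-one (mesityl oxide); 14 allyltrimethylsilane
Product: 15 4,4-dimethylhept-6-en-2-one
Conditions: TiCl4, CH2Cl2, −78 °C
Reagents that add atoms: none
Why: Hosomi–Sakurai conjugate allylation of the β,β-disubstituted enone builds the quaternary C4 with its two methyl groups and the terminal alkene C1=C2.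

Step 10
Reactants: 15 4,4-dimethylhept-6-en-2-one; 16 acetaldehyde
Product: 17 2-hydroxy-6,6-dimethylnon-8-en-4-one (racemic)
Conditions: LiN(iPr)2, THF, −78 °C; then 16
Reagents that add atoms: none
Why: Kinetic deprotonation takes the methyl proton, not the neopentyl methylene, and the lithium enolate adds to acetaldehyde (aldol) to attach C8 and C17.

Step 11
Reactants: 17 2-hydroxy-6,6-dimethylnon-8-en-4-one
Product: 19 (E)-6,6-dimethylnona-2,8-dien-4-one, via β-mesyloxy ketone 18 (not isolated)
Conditions: MeSO2Cl, Et3N, CH2Cl2, 0 °C → rt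
Reagents that add atoms: none
Why: Mesylation and E1cB elimination of the β-mesyloxy ketone give the conjugated (E)-enone.

Step 12
Reactants: 19 (E)-6,6-dimethylnona-2,8-dien-4-one
Product: 20 tert-butyl{[(2E,4Z)-6,6-dimethylnona-2,4,8-trien-4-yl]oxy}dimethylsilane
Conditions: tBuMe2SiOTf, Et3N, CH2Cl2, −78 → 0 °C
Reagents that add atoms: tert-butyldimethylsilyl trifluoromethanesulfonate, CC(C)(C)[Si](C)(C)OS(=O)(=O)C(F)(F)F
Why: Soft enolisation of the enone towards the α′-methylene C5 gives the cross-conjugated 2-silyloxydiene, with the tert-alkyl group trans to the propenyl group (Z enol ether), the geometry the tether needs.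

Step 13
Reactants: 20 tert-butyl{[(2E,4Z)-6,6-dimethylnona-2,4,8-trien-4-yl]oxy}dimethylsilane; 12 iodobutenolide
Product: 22 (S)-3-{(5Z,7E)-6-[(tert-butyldimethylsilyl)oxy]-4,4-dimethylnona-5,7-dien-1-yl}-5-{(1S,2S)-1-[(tert-butyldimethylsilyl)oxy]-2-[(4-methoxybenzyl)oxy]-2-methylbut-3-en-1-yl}furan-2(5H)-one, via B-alkyl-9-BBN borane 21 (not isolated)
Conditions: 9-BBN, THF, 0 °C → rt; then 12, PdCl2(dppf)·CH2Cl2 (5 mol%), AsPh3 (5 mol%), aq. K3PO4, DMF/THF, rt
Reagents that add atoms: none
Why: 9-BBN should hydroborate only the unhindered terminal alkene (anti-Markovnikov), and B-alkyl Suzuki–Miyaura coupling of the borane with the α-iodobutenolide forms the C1–C10 bond at room temperature without touching the silyl enol ether.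

Step 14
Reactants: 22 silyloxydiene–butenolide triene
Product: 23 tricyclic cycloadduct: Δ6 C6 tert-butyldimethylsilyl enol ether of the 20,11-γ-lactone (labdane numbering; 5α-H, 9α-H, 10β-C20, 8β-CH3, 11S, 12S-OSi, 13S-OPMB, Δ14)
Conditions: toluene (5 mmol/L), 2,6-di-tert-butyl-4-methylphenol (5 mol%), 180 °C, sealed tube
Reagents that add atoms: none
Why: Thermal intramolecular Diels–Alder reaction of the 2-silyloxydiene C5=C6–C7=C8 with the butenolide alkene C9=C10 through a concerted, suprafacial [4+2] transition state; the closest known reaction type is the type 1 intramolecular cycloaddition of 1,3,9-decatrienes carrying the activating carbonyl on the tethered dienophile carbon, including silyloxydiene and butenolide cases. Ring B closes as the cyclohexene by both new bonds (C8–C9, C5–C10), and ring A closes through the C5–C10 bond with the four-carbon tether C1–C4 in a chair-like, fused arrangement. The lactone carbonyl C20 and C11, held cis by the butenolide, lie endo under C6/C7 while the tether stays exo, which places H-5 trans to C20 (trans-decalin), H-9 cis to H-5 and, from the E-propenyl terminus, the C8 methyl on the C20 face. The absolute sense comes from C11: its bulky C12 side chain shields one face of the flat butenolide, so the diene adds anti to it and C5, C9, C10 (and C8) follow. The step needs π-facial and endo selectivity, secured by the γ-substituent and by the cyclic, Z-locked dienophile; regiochemistry is fixed by the tether (against the electronic preference of the diene, hence the high temperature), ring closure is helped by the gem-dimethyl group at C4, and the quaternary C4 and the E-propenyl group leave no path for 1,5-hydrogen shifts.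

Step 15
Reactants: 23 tricyclic cycloadduct
Product: 24 Δ7-6-ketone (C6=O, C7=C8) of the 20,11-γ-lactone, 12S-OSi, 13S-OPMB
Conditions: Pd(OAc)2 (1.2 equiv), MeCN, 40 °C
Reagents that add atoms: none
Why: Saegusa–Ito oxidation: the silyl enol ether gives an oxa-π-allyl palladium species at C7 whose β-hydride elimination can only take H-8, so the enone forms regiospecifically.

Step 16
Reactants: 24 Δ7-6-ketone
Product: 25 7α,8α-epoxy-6-ketone
Conditions: tBuOOH, DBU, CH2Cl2, 0 °C → rt
Reagents that add atoms: tert-butyl hydroperoxide, CC(C)(C)OO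
Why: Nucleophilic (Weitz–Scheffer) epoxidation; the hydroperoxide anion adds to C8 from the α-face because the β-face is covered by the lactone bridge on C9/C10, which sets the C8–O bond α and the methyl β.

Step 17
Reactants: 25 7α,8α-epoxy-6-ketone
Product: 26 8α-hydroxy-6-ketone
Conditions: SmI2 (2.5 equiv), THF/MeOH, −90 °C
Reagents that add atoms: none
Why: Samarium diiodide reduces the α,β-epoxy ketone by electron transfer and cleaves the C7–O bond, giving the β-hydroxy ketone with C8 untouched; lactone and silyl ether are inert.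

Step 18
Reactants: 26 8α-hydroxy-6-ketone
Product: 27 12S-alcohol (C12 silyl ether removed)
Conditions: HF·pyridine, pyridine/THF, 0 °C → rt
Reagents that add atoms: none
Why: Buffered fluoride cleavage of the secondary silyl ether leaves the lactone, the β-hydroxy ketone and the PMB ether intact.

Step 19
Reactants: 27 12S-alcohol
Product: 28 12S-methanesulfonate
Conditions: MeSO2Cl, Et3N, CH2Cl2, −20 °C
Reagents that add atoms: methanesulfonyl chloride, CS(=O)(=O)Cl
Why: Sulfonylation (sulfene pathway) of the only secondary hydroxyl; the tertiary C8 hydroxyl should not react at this temperature.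

Step 20
Reactants: 28 12S-methanesulfonate
Product: 30 (12R,13S)-13-[(4-methoxybenzyl)oxy]labd-14-ene-6β,8α,12,20-tetraol, via 11,12-epoxide 29 (not isolated)
Conditions: LiAlH4 (excess), THF, 0 → 50 °C; aq. NaOH work-up
Reagents that add atoms: none
Why: LiAlH4 reduces the C6 ketone from the open α-face (6β-OH, anti to the C8 alkoxide) and the γ-lactone to the C20/C11 dialkoxide; the C11 alkoxide then displaces the neighbouring mesylate with inversion (Payne-type epoxide closure, 12S → 12R), and hydride opens the epoxide at C11, the carbon not flanked by the quaternary C13, so the former lactone oxygen ends on C12 and C11 becomes a methylene.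

Step 21
Reactants: 30 13-O-PMB tetraol
Product: 31 (12R,13S)-6β,8α,12,20-tetraacetoxy-13-[(4-methoxybenzyl)oxy]labd-14-ene
Conditions: Ac2O, Et3N, 4-(dimethylamino)pyridine, CH2Cl2, 40 °C
Reagents that add atoms: acetic anhydride, CC(=O)OC(C)=O
Why: Pyridine-catalysed acylation esterifies the primary, the two secondary and, on warming, the tertiary C8 hydroxyl, while the C13 oxygen stays blocked as its PMB ether.

Step 22
Reactants: 31 tetraacetate PMB ether
Product: 32 (12R,13S)-6β,8α,12,20-tetraacetoxylabd-14-en-13-ol (target)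
Conditions: 2,3-dichloro-5,6-dicyano-1,4-benzoquinone, CH2Cl2/aq. pH 7 phosphate buffer, 0 °C
Reagents that add atoms: none
Why: Oxidative cleavage of the p-methoxybenzyl ether (hydride abstraction, hydrolysis of the oxocarbenium ion) frees the tertiary C13 alcohol under neutral conditions, so no acyl migration from C12 is expected.

**Compound list**

1 | 2-methyl-2-vinyloxirane (racemic) | C=CC1(C)CO1 | starting material
2 | 4-methoxybenzyl alcohol | COc1ccc(CO)cc1 | starting material
3 | (S)-2-[(4-methoxybenzyl)oxy]-2-methylbut-3-en-1-ol | C=C[C@](C)(OCc1ccc(OC)cc1)CO | intermediate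
4 | (S)-2-[(4-methoxybenzyl)oxy]-2-methylbut-3-enal | C=C[C@](C)(OCc1ccc(OC)cc1)C=O | intermediate
5 | (triphenylphosphoranylidene)acetaldehyde | O=CC=P(c1ccccc1)(c1ccccc1)c1ccccc1 | starting material
6 | (S,E)-4-[(4-methoxybenzyl)oxy]-4-methylhexa-2,5-dienal | C=C[C@](C)(OCc1ccc(OC)cc1)/C=C/C=O | intermediate
7 | methyl [bis(2,2,2-trifluoroethoxy)phosphoryl]acetate | COC(=O)CP(=O)(OCC(F)(F)F)OCC(F)(F)F | starting material
8 | methyl (2Z,4E,6S)-6-[(4-methoxybenzyl)oxy]-6-methylocta-2,4,7-trienoate | C=C[C@](C)(OCc1ccc(OC)cc1)/C=C/C=C\C(=O)OC | intermediate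
9 | methyl (Z)-3-[(2R,3S)-3-{(S)-2-[(4-methoxybenzyl)oxy]but-3-en-2-yl}oxiran-2-yl]prop-2-enoate | C=C[C@](C)(OCc1ccc(OC)cc1)[C@H]1O[C@@H]1/C=C\C(=O)OC | intermediate
10 | (S)-5-{(1S,2S)-1-hydroxy-2-[(4-methoxybenzyl)oxy]-2-methylbut-3-en-1-yl}furan-2(5H)-one | C=C[C@](C)(OCc1ccc(OC)cc1)[C@@H](O)[C@H]1OC(=O)C=C1 | intermediate
11 | (S)-5-{(1S,2S)-1-[(tert-butyldimethylsilyl)oxy]-2-[(4-methoxybenzyl)oxy]-2-methylbut-3-en-1-yl}furan-2(5H)-one | C=C[C@](C)(OCc1ccc(OC)cc1)[C@@H](O[Si](C)(C)C(C)(C)C)[C@H]1OC(=O)C=C1 | intermediate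
12 | (S)-5-{(1S,2S)-1-[(tert-butyldimethylsilyl)oxy]-2-[(4-methoxybenzyl)oxy]-2-methylbut-3-en-1-yl}-3-iodofuran-2(5H)-one | C=C[C@](C)(OCc1ccc(OC)cc1)[C@@H](O[Si](C)(C)C(C)(C)C)[C@H]1OC(=O)C([I])=C1 | intermediate
13 | 4-methylpent-3-en-2-one (mesityl oxide) | CC(=O)C=C(C)C | starting material
14 | allyltrimethylsilane | C=CC[Si](C)(C)C | starting material
15 | 4,4-dimethylhept-6-en-2-one | CC(=O)CC(C)(C)CC=C | intermediate
16 | acetaldehyde | CC=O | starting material
17 | 2-hydroxy-6,6-dimethylnon-8-en-4-one (racemic) | CC(O)CC(=O)CC(C)(C)CC=C | intermediate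
18 | 6,6-dimethyl-4-oxonon-8-en-2-yl methanesulfonate (not isolated) | CC(OS(C)(=O)=O)CC(=O)CC(C)(C)CC=C | intermediate
19 | (E)-6,6-dimethylnona-2,8-dien-4-one | C/C=C/C(=O)CC(C)(C)CC=C | intermediate
20 | tert-butyl{[(2E,4Z)-6,6-dimethylnona-2,4,8-trien-4-yl]oxy}dimethylsilane | C/C=C/C(O[Si](C)(C)C(C)(C)C)=C/C(C)(C)CC=C | intermediate
21 | B-alkyl-9-BBN borane from 20 (boron on C1; not isolated) | C/C=C/C(O[Si](C)(C)C(C)(C)C)=C/C(C)(C)CCCB1C2CCCC1CCC2 | intermediate
22 | silyloxydiene–butenolide triene (full name in step 13) | C=C[C@](C)(OCc1ccc(OC)cc1)[C@@H](O[Si](C)(C)C(C)(C)C)[C@H]1OC(=O)C(CCCC(C)(C)/C=C(O[Si](C)(C)C(C)(C)C)/C=C/C)=C1 | intermediate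
23 | tricyclic cycloadduct: C6 silyl enol ether (Δ6), 20,11-γ-lactone, 5α-H, 9α-H, 8β-CH3, 12S-OSi, 13S-OPMB | C=C[C@](C)(OCc1ccc(OC)cc1)[C@@H](O[Si](C)(C)C(C)(C)C)[C@H]2OC(=O)[C@@]3(CCCC(C)(C)[C@@H]3C(O[Si](C)(C)C(C)(C)C)=C[C@@H]4C)[C@@H]24 | intermediate
24 | Δ7-6-ketone of the 20,11-γ-lactone | C=C[C@](C)(OCc1ccc(OC)cc1)[C@@H](O[Si](C)(C)C(C)(C)C)[C@H]2OC(=O)[C@@]3(CCCC(C)(C)[C@@H]3C(=O)C=C4C)[C@@H]24 | intermediate
25 | 7α,8α-epoxy-6-ketone | C=C[C@](C)(OCc1ccc(OC)cc1)[C@@H](O[Si](C)(C)C(C)(C)C)[C@H]2OC(=O)[C@@]3(CCCC(C)(C)[C@@H]3C(=O)[C@H]5O[C@]54C)[C@@H]24 | intermediate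
26 | 8α-hydroxy-6-ketone | C=C[C@](C)(OCc1ccc(OC)cc1)[C@@H](O[Si](C)(C)C(C)(C)C)[C@H]2OC(=O)[C@@]3(CCCC(C)(C)[C@@H]3C(=O)C[C@@]4(C)O)[C@@H]24 | intermediate
27 | 12S-alcohol (8α-hydroxy-6-ketone, 20,11-γ-lactone) | C=C[C@](C)(OCc1ccc(OC)cc1)[C@@H](O)[C@H]2OC(=O)[C@@]3(CCCC(C)(C)[C@@H]3C(=O)C[C@@]4(C)O)[C@@H]24 | intermediate
28 | 12S-methanesulfonate | C=C[C@](C)(OCc1ccc(OC)cc1)[C@@H](OS(C)(=O)=O)[C@H]2OC(=O)[C@@]3(CCCC(C)(C)[C@@H]3C(=O)C[C@@]4(C)O)[C@@H]24 | intermediate
29 | (11S,12R)-11,12-epoxide of the 6β,8α,20-triol (alkoxide in the flask; not isolated) | C=C[C@](C)(OCc1ccc(OC)cc1)[C@@H]5O[C@H]5[C@@H]1[C@@]2(CO)CCCC(C)(C)[C@@H]2[C@H](O)C[C@@]1(C)O | intermediate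
30 | (12R,13S)-13-[(4-methoxybenzyl)oxy]labd-14-ene-6β,8α,12,20-tetraol | C=C[C@](C)(OCc1ccc(OC)cc1)[C@@H](C[C@@H]1[C@@]2(CO)CCCC(C)(C)[C@@H]2[C@H](O)C[C@@]1(C)O)O | intermediate
31 | (12R,13S)-6β,8α,12,20-tetraacetoxy-13-[(4-methoxybenzyl)oxy]labd-14-ene | C=C[C@](C)(OCc1ccc(OC)cc1)[C@@H](C[C@@H]1[C@@]2(COC(C)=O)CCCC(C)(C)[C@@H]2[C@H](OC(C)=O)C[C@@]1(C)OC(C)=O)OC(C)=O | intermediate
32 | (12R,13S)-6β,8α,12,20-tetraacetoxylabd-14-en-13-ol | C=C[C@](C)(O)[C@@H](C[C@@H]1[C@@]2(COC(C)=O)CCCC(C)(C)[C@@H]2[C@H](OC(C)=O)C[C@@]1(C)OC(C)=O)OC(C)=O | target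

**Totals and risks**

Total step count: 22. Longest linear sequence: 18 steps (steps 1–8, then 13–22).

Steps most likely to fail:

Step 14 (key step). The cycloaddition is electronically mismatched (the nucleophilic C5 terminus of the silyloxydiene must bond to the α-carbon C10) and needs prolonged heating. The likely failure is loss of the silyl enol ether (protodesilylation, silyl migration) before ring closure, with incomplete endo preference as a second concern. The fallback sets out from 22 and returns at 24. The dienol ether is hydrolysed (oxalic acid, wet THF) to the enone lactone F1, which is re-enolised with iPr3SiOTf/Et3N to the far more robust triisopropylsilyl dienol ether F2. This can be heated to 200–220 °C in 1,2-dichlorobenzene to give the triisopropylsilyl cycloadduct F3. Dilute HCl in THF then gives the saturated C6 ketone F4, and 2-iodoxybenzoic acid in DMSO at 70 °C dehydrogenates it to 24; this is the only direction open, because C4 and C10 carry no hydrogen. The Saegusa oxidation is thus replaced by a ketone dehydrogenation.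

Step 20. Hydride may attack the sulfur of the hindered mesylate (returning the 12S alcohol), or the C20 alkoxide may open the epoxide to a tetrahydrofuran faster than hydride does. The fallback sets out from 27 and returns at 30. Dess–Martin periodinane oxidises the C12 alcohol to the α-acyloxy ketone F5. SmI2 (THF/MeOH, −78 °C) cleaves the C11–O bond by electron transfer and gives the 12-oxo-20-carboxylic acid F6. (S)-1-Methyl-3,3-diphenyltetrahydro-1H,3H-pyrrolo[1,2-c][1,3,2]oxazaborole (the S-configured CBS catalyst) with catecholborane at −78 °C should reduce the C12 ketone under reagent control (tert-alkyl against primary alkyl) to the 12R-hydroxy acid F7. LiAlH4 then reduces the acid and the C6 ketone to 30. The oxygen shuttle is replaced by reductive excision of the lactone oxygen and a reagent-controlled ketone reduction.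

Step 13. The silyl dienol ether may be hydroborated or hydrolysed during the coupling, and the butenolide centre C11 may epimerise under the basic conditions. The fallback sets out from 19 and 12 and returns at 22. NaBH4/CeCl3·7H2O reduces enone 19 to the allylic alcohol F8, which is protected as the triethylsilyl ether F9. 9-BBN gives the alkylborane F10, and the same palladium-catalysed coupling with 12 gives the coupled butenolide F11, which carries no enol ether. Pyridinium p-toluenesulfonate in MeOH removes only the triethylsilyl group and gives the allylic alcohol F12. MnO2 oxidises it to the enone lactone F13 (the same structure as F1), and tBuMe2SiOTf/Et3N converts this into 22. The diene oxygen is thus carried through the coupling as a masked allylic alcohol.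

Further compounds

F1 | step 14 | enone lactone: (S)-5-{(1S,2S)-1-[(tert-butyldimethylsilyl)oxy]-2-[(4-methoxybenzyl)oxy]-2-methylbut-3-en-1-yl}-3-[(E)-4,4-dimethyl-6-oxonon-7-en-1-yl]furan-2(5H)-one | C=C[C@](C)(OCc1ccc(OC)cc1)[C@@H](O[Si](C)(C)C(C)(C)C)[C@H]1OC(=O)C(CCCC(C)(C)CC(=O)/C=C/C)=C1
F2 | step 14 | triisopropylsilyl dienol ether analogue of 22 | C=C[C@](C)(OCc1ccc(OC)cc1)[C@@H](O[Si](C)(C)C(C)(C)C)[C@H]1OC(=O)C(CCCC(C)(C)/C=C(O[Si](C(C)C)(C(C)C)C(C)C)/C=C/C)=C1
F3 | step 14 | triisopropylsilyl cycloadduct (analogue of 23) | C=C[C@](C)(OCc1ccc(OC)cc1)[C@@H](O[Si](C)(C)C(C)(C)C)[C@H]2OC(=O)[C@@]3(CCCC(C)(C)[C@@H]3C(O[Si](C(C)C)(C(C)C)C(C)C)=C[C@@H]4C)[C@@H]24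
F4 | step 14 | saturated C6 ketone (8β-methyl, 8α-H) of the 20,11-γ-lactone | C=C[C@](C)(OCc1ccc(OC)cc1)[C@@H](O[Si](C)(C)C(C)(C)C)[C@H]2OC(=O)[C@@]3(CCCC(C)(C)[C@@H]3C(=O)C[C@@H]4C)[C@@H]24
F5 | step 20 | 12-ketone (α-acyloxy ketone) of the 8α-hydroxy-6-oxo-20,11-γ-lactone | C=C[C@](C)(OCc1ccc(OC)cc1)C(=O)[C@H]2OC(=O)[C@@]3(CCCC(C)(C)[C@@H]3C(=O)C[C@@]4(C)O)[C@@H]24
F6 | step 20 | (13S)-8α-hydroxy-13-[(4-methoxybenzyl)oxy]-6,12-dioxolabd-14-en-20-oic acid | C=C[C@](C)(OCc1ccc(OC)cc1)C(=O)C[C@@H]1[C@@]2(C(=O)O)CCCC(C)(C)[C@@H]2C(=O)C[C@@]1(C)O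
F7 | step 20 | (12R,13S)-8α,12-dihydroxy-13-[(4-methoxybenzyl)oxy]-6-oxolabd-14-en-20-oic acid | C=C[C@](C)(OCc1ccc(OC)cc1)[C@H](O)C[C@@H]1[C@@]2(C(=O)O)CCCC(C)(C)[C@@H]2C(=O)C[C@@]1(C)O
F8 | step 13 | (E)-6,6-dimethylnona-2,8-dien-4-ol (racemic) | C/C=C/C(O)CC(C)(C)CC=C
F9 | step 13 | {[(E)-6,6-dimethylnona-2,8-dien-4-yl]oxy}triethylsilane | C/C=C/C(O[Si](CC)(CC)CC)CC(C)(C)CC=C
F10 | step 13 | B-alkyl-9-BBN borane from F9 | C/C=C/C(O[Si](CC)(CC)CC)CC(C)(C)CCCB1C2CCCC1CCC2
F11 | step 13 | coupled butenolide with the C6 triethylsilyl ether side chain | C=C[C@](C)(OCc1ccc(OC)cc1)[C@@H](O[Si](C)(C)C(C)(C)C)[C@H]1OC(=O)C(CCCC(C)(C)CC(O[Si](CC)(CC)CC)/C=C/C)=C1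
F12 | step 13 | coupled butenolide with the free C6 allylic alcohol | C=C[C@](C)(OCc1ccc(OC)cc1)[C@@H](O[Si](C)(C)C(C)(C)C)[C@H]1OC(=O)C(CCCC(C)(C)CC(O)/C=C/C)=C1
F13 | step 13 | enone lactone (same structure as F1) | C=C[C@](C)(OCc1ccc(OC)cc1)[C@@H](O[Si](C)(C)C(C)(C)C)[C@H]1OC(=O)C(CCCC(C)(C)CC(=O)/C=C/C)=C1
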